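**Retrosynthetic overview**
1. Labels used: C1 lactone C=O, C3 CH–OO, C4 C(Me)–O(lactone), C5 CH2, C6 C(Me)(chain)–OO. Ring A is the γ-lactone, ring B the 1,2-dioxane.
2. Last bond: C6–CH3, by methyl transfer to the bicyclic peroxycarbenium ion made from a C6 methoxy peroxyketal (sets C6).
3. Ring B: both peroxide C–O bonds come from H2O2. C6–OO forms by hydroperoxyketalisation of a C6 ketone, C3–OO by intramolecular peroxy-Michael addition to the butenolide (sets C3, cis fusion).
4. The ketone comes from Negishi acylation of the acid chloride of (S)-4-methylmuconolactone with 12-phenyldodecylzinc bromide (from PhMgBr and 1,12-dibromododecane).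
5. Ring A is made first: the C4–O bond forms by carboxy-Michael lactonisation of 3-methyl-cis,cis-muconic acid (from 4-methylcatechol), followed by resolution (sets C4). Order: ring A, then ring B.

Assumption: the 1-phenylethylamine enantiomer used is the one whose less soluble salt with acid 6 contains the (S)-acid.

**Route**

Step 1
Reactants: 1 phenylmagnesium bromide; 2 1,12-dibromododecane
Product: 3 (12-bromododecyl)benzene
Conditions: Li2CuCl4 (3 mol%), NMP (4 equiv), THF, 0 → 20 °C; 2 in threefold excess (recovered)
Reagents that add atoms: none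
Why: Copper-catalysed Kochi-type cross-coupling of a Grignard reagent with a primary alkyl bromide; the excess of dibromide suppresses double arylation.

Step 2
Reactants: 4 4-methylcatechol
Product: 5 (2Z,4Z)-3-methylhexa-2,4-dienedioic acid (3-methyl-cis,cis-muconic acid)
Conditions: AcOOH (2.5 equiv) in AcOH, FeCl3 (0.5 mol%), 15–20 °C, dark, 48 h; 5 crystallises
Reagents that add atoms: peracetic acid, CC(=O)OO; water, O
Why: Peracid intradiol oxidative cleavage of the catechol between the two hydroxylated carbons; both ring double bonds are carried over unchanged, hence Z,Z.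

Step 3
Reactants: 5 (2Z,4Z)-3-methylhexa-2,4-dienedioic acid
Product: 6 rac-2-(2-methyl-5-oxo-2,5-dihydrofuran-2-yl)acetic acid (racemic 4-methylmuconolactone)
Conditions: 1 M aq. HCl, 60 °C, 2 h; recrystallise
Reagents that add atoms: none
Why: Intramolecular carboxy-Michael addition (5-exo cycloisomerisation) in which the carboxyl at the end of the unsubstituted Z-alkene adds to the methyl-bearing alkene carbon, forming the lactone C4–O bond and the quaternary centre C4 as a racemate.

Step 4
Reactants: 6 rac-2-(2-methyl-5-oxo-2,5-dihydrofuran-2-yl)acetic acid; 7 1-phenylethylamine (enantiomer as required to crystallise the salt of the (S)-acid)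
Product: 8 1-phenylethylammonium (S)-2-(2-methyl-5-oxo-2,5-dihydrofuran-2-yl)acetate
Conditions: 7 (1.0 equiv), EtOH/EtOAc, fractional crystallisation to constant rotation (2–3 crops)
Reagents that add atoms: none
Why: Classical resolution through diastereomeric ammonium carboxylate salts, which fixes C4 as S, the one stereocentre that is not relayed from another.

Step 5
Reactants: 8 1-phenylethylammonium (S)-2-(2-methyl-5-oxo-2,5-dihydrofuran-2-yl)acetate; 3 (12-bromododecyl)benzene
Product: 12 (S)-5-methyl-5-(2-oxo-14-phenyltetradecyl)furan-2(5H)-one, via free (S)-acid 9 (not isolated), via acid chloride 10 (not isolated), via alkylzinc bromide 11 (not isolated)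
Conditions: 1 M HCl/EtOAc; (COCl)2, DMF (cat.), CH2Cl2, 0 → 20 °C; separately 3, Zn, LiCl, THF, 50 °C; then Pd(PPh3)4 (3 mol%), THF, 0 → 20 °C
Reagents that add atoms: none
Why: Negishi acylation, in which the alkylzinc bromide transmetalates to the acylpalladium species from the acid chloride and the ketone forms under non-basic conditions that leave the butenolide and C4 untouched.

Step 6
Reactants: 12 (S)-5-methyl-5-(2-oxo-14-phenyltetradecyl)furan-2(5H)-one
Product: 13 (5S)-5-(2-hydroperoxy-2-methoxy-14-phenyltetradecyl)-5-methylfuran-2(5H)-one (both epimers at the ketal carbon)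
Conditions: urea·H2O2 (5 equiv), Sc(OTf)3 (10 mol%), MeOH, 20 °C
Reagents that add atoms: urea–hydrogen peroxide adduct (supplies H2O2), NC(N)=O.OO; methanol, CO
Why: Lewis-acid-catalysed hydroperoxyketalisation of the ketone (H2O2 and MeOH add through the oxocarbenium ion) forms the first peroxide C–O bond at C6; the ketal centre is a mixture of no consequence because it is ionised in step 8.

Step 7
Reactants: 13 (5S)-5-(2-hydroperoxy-2-methoxy-14-phenyltetradecyl)-5-methylfuran-2(5H)-one
Product: 14 (4aS,7aS)-3-methoxy-4a-methyl-3-(12-phenyldodecyl)tetrahydro-3H-furo[3,2-c][1,2]dioxin-6(4H)-one (both epimers at the ketal carbon C6)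
Conditions: Et2NH (0.3 equiv), CF3CH2OH, 20 °C
Reagents that add atoms: none
Why: Amine-catalysed intramolecular 6-exo peroxy-Michael addition of the hydroperoxide to the butenolide; the tether through C5 allows attack only on the butenolide face that carries the side chain, which gives the cis-fused ring B and C3 as S.

Step 8
Reactants: 14 (4aS,7aS)-3-methoxy-4a-methyl-3-(12-phenyldodecyl)tetrahydro-3H-furo[3,2-c][1,2]dioxin-6(4H)-one
Product: 15 plakortolide L, (3S,4aS,7aS)-3,4a-dimethyl-3-(12-phenyldodecyl)tetrahydro-3H-furo[3,2-c][1,2]dioxin-6(4H)-one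
Conditions: AlMe3 (3 equiv), TMSOTf (0.2 equiv), CH2Cl2, −78 → −40 °C; aq. Rochelle salt
Reagents that add atoms: trimethylaluminium, C[Al](C)C
Why: Proposed new method: Lewis-acid ionisation of the methoxy group (TMSOTf to start, Me2AlOTf thereafter) gives the cyclic tertiary peroxycarbenium ion common to both epimers of 14, and AlMe3 transfers methyl to C6 along the pseudo-axial, chair-like trajectory of the half-chair that keeps the C4 lactone oxygen pseudo-axial and the C4 methyl pseudo-equatorial (the other half-chair would put the incoming methyl 1,3-diaxial to the C4 methyl), so methyl should enter cis to the lactone oxygen and the chain should end equatorial, which is 6S; the closest known reaction types are Lewis-acid-mediated allylsilane and enol-silane additions to cyclic peroxyketals through peroxycarbenium ions and AlMe3 C-methylation of glycosyl and ketal oxocarbenium ions (including trioxane lactol derivatives whose O–O bond survives AlMe3 at low temperature), while methyl transfer to a peroxycarbenium ion has not been described.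

**Compound list**
1 | phenylmagnesium bromide | Br[Mg]c1ccccc1 | starting material
2 | 1,12-dibromododecane | BrCCCCCCCCCCCCBr | starting material
3 | (12-bromododecyl)benzene | BrCCCCCCCCCCCCc1ccccc1 | intermediate
4 | 4-methylcatechol (4-methylbenzene-1,2-diol) | Cc1ccc(O)c(O)c1 | starting material
5 | (2Z,4Z)-3-methylhexa-2,4-dienedioic acid | O=C(O)/C=C(C)\C=C/C(=O)O | intermediate
6 | rac-2-(2-methyl-5-oxo-2,5-dihydrofuran-2-yl)acetic acid | CC1(CC(=O)O)C=CC(=O)O1 | intermediate
7 | 1-phenylethylamine (one enantiomer, drawn without its configuration here and in salt 8) | CC(N)c1ccccc1 | starting material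
8 | 1-phenylethylammonium (S)-2-(2-methyl-5-oxo-2,5-dihydrofuran-2-yl)acetate | C[C@]1(CC(=O)[O-])C=CC(=O)O1.CC([NH3+])c1ccccc1 | intermediate
9 | (S)-2-(2-methyl-5-oxo-2,5-dihydrofuran-2-yl)acetic acid | C[C@]1(CC(=O)O)C=CC(=O)O1 | intermediate
10 | (S)-2-(2-methyl-5-oxo-2,5-dihydrofuran-2-yl)acetyl chloride | C[C@]1(CC(=O)Cl)C=CC(=O)O1 | intermediate
11 | (12-phenyldodecyl)zinc bromide | Br[Zn]CCCCCCCCCCCCc1ccccc1 | intermediate
12 | (S)-5-methyl-5-(2-oxo-14-phenyltetradecyl)furan-2(5H)-one | C[C@]1(CC(=O)CCCCCCCCCCCCc2ccccc2)C=CC(=O)O1 | intermediate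
13 | (5S)-5-(2-hydroperoxy-2-methoxy-14-phenyltetradecyl)-5-methylfuran-2(5H)-one, ketal carbon as both epimers | C[C@]1(CC(OC)(OO)CCCCCCCCCCCCc2ccccc2)C=CC(=O)O1 | intermediate
14 | (4aS,7aS)-3-methoxy-4a-methyl-3-(12-phenyldodecyl)tetrahydro-3H-furo[3,2-c][1,2]dioxin-6(4H)-one, ketal carbon as both epimers | COC1(CCCCCCCCCCCCc2ccccc2)C[C@]2(C)OC(=O)C[C@@H]2OO1 | intermediate
15 | plakortolide L, (3S,4aS,7aS)-3,4a-dimethyl-3-(12-phenyldodecyl)tetrahydro-3H-furo[3,2-c][1,2]dioxin-6(4H)-one | C[C@]1(CCCCCCCCCCCCc2ccccc2)C[C@]2(C)OC(=O)C[C@@H]2OO1 | target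

**Step count and risks**

Total steps: 8. Longest linear sequence: 7 (steps 2–8, from 4-methylcatechol).

Three steps most likely to fail:

Step 8 (the proposed new methyl transfer). The peroxycarbenium ion may fragment, or the facial preference may be lower than or opposite to the prediction. The fallback uses known chemistry, sets out from ketone 12 and returns at 15. Ketone 12 is methylenated under non-basic Lombardo conditions (Zn, CH2Br2, TiCl4, THF/CH2Cl2, 0 °C) to the 1,1-disubstituted alkene (S)-5-methyl-5-(2-methylidene-14-phenyltetradecyl)furan-2(5H)-one F1. Mukaiyama–Isayama hydroperoxysilylation (Co(thd)2 cat., O2, Et3SiH, 1,2-dichloroethane, 20 °C) gives the tertiary triethylsilyl peroxide F2 as both C6 epimers. Dilute HCl in wet THF frees the tertiary hydroperoxide F3. Et2NH in CF3CH2OH then closes ring B by the same peroxy-Michael addition, giving 15 together with its C6 epimer F4, which is removed by chromatography. C6 is then uncontrolled (about 1:1), so this costs half the material.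

Step 7 (first closure of ring B on this substrate). The methoxy hydroperoxide may cyclise sluggishly or decompose under amine catalysis. The fallback sets out from ketone 12 and returns at 14. Ketone 12 is treated with anhydrous H2O2 (from urea·H2O2) and a trace of camphorsulfonic acid in CF3CH2OH to form the hydroperoxy hemiketal F5 (not isolated). Addition of Et2NH closes it in the same pot to the bicyclic peroxyhemiketal F6, a 1,2-dioxan-3-ol. The anomeric hydroxyl is then exchanged for methoxyl (MeOH, cat. camphorsulfonic acid, 20 °C) to give 14.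

Step 4 (resolution). The salt may not crystallise well. The fallback sets out from racemic acid 6 and returns at free acid 9. The enantiomers of 6 are separated by preparative supercritical-fluid chromatography on a cellulose tris(3,5-dichlorophenylcarbamate) phase (CO2/MeOH with 0.1% formic acid), and the (S)-acid 9 is taken directly into the acid chloride stage of step 5. No new compound is made.

**Further compounds**
F1 | step 8 | (S)-5-methyl-5-(2-methylidene-14-phenyltetradecyl)furan-2(5H)-one | C[C@]1(CC(=C)CCCCCCCCCCCCc2ccccc2)C=CC(=O)O1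
F2 | step 8 | (5S)-5-methyl-5-[2-methyl-14-phenyl-2-(triethylsilylperoxy)tetradecyl]furan-2(5H)-one, both C6 epimers | C[C@]1(CC(C)(OO[Si](CC)(CC)CC)CCCCCCCCCCCCc2ccccc2)C=CC(=O)O1
F3 | step 8 | (5S)-5-(2-hydroperoxy-2-methyl-14-phenyltetradecyl)-5-methylfuran-2(5H)-one, both C6 epimers | C[C@]1(CC(C)(OO)CCCCCCCCCCCCc2ccccc2)C=CC(=O)O1
F4 | step 8 | C6 epimer of 15, (3R,4aS,7aS)-3,4a-dimethyl-3-(12-phenyldodecyl)tetrahydro-3H-furo[3,2-c][1,2]dioxin-6(4H)-one | C[C@@]1(CCCCCCCCCCCCc2ccccc2)C[C@]2(C)OC(=O)C[C@@H]2OO1
F5 | step 7 | (5S)-5-(2-hydroperoxy-2-hydroxy-14-phenyltetradecyl)-5-methylfuran-2(5H)-one | C[C@]1(CC(O)(OO)CCCCCCCCCCCCc2ccccc2)C=CC(=O)O1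
F6 | step 7 | (4aS,7aS)-3-hydroxy-4a-methyl-3-(12-phenyldodecyl)tetrahydro-3H-furo[3,2-c][1,2]dioxin-6(4H)-one | OC1(CCCCCCCCCCCCc2ccccc2)C[C@]2(C)OC(=O)C[C@@H]2OO1
F0 | step 4 | none | none
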